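**Retrosynthetic overview**
1. Target 12 ⇐ benzofuran ester 10 by hydrolysis and loss of CO2; the CO2Me group at C5 is a traceless control group.
2. 10 ⇐ aryl iodide 4 + arylalkyne 8: C(sp2)–C(sp) coupling, then closure of the furan through the C2–O1 bond (key step). The furan is the only ring built; both benzene rings are bought.
3. 4 ⇐ methyl 2,4,6-trihydroxybenzoate 1: O-prenylation at the 4-OH, aromatic Claisen rearrangement (gives the 1,1-dimethylallyl group; one product by symmetry), iodination of the last ring C–H.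
4. 8 ⇐ 3,5-dihydroxybenzaldehyde 5: 2,6-dibromination, twofold prenyl Stille coupling, aldehyde-to-alkyne homologation.

Assumption: the target has no stereocentre and no E/Z-stereogenic double bond, so it is achiral and "single enantiomer" is read as the single compound drawn.

**Route**

Step 1
Reactants: 1 methyl 2,4,6-trihydroxybenzoate
Product: 2 methyl 2,6-dihydroxy-4-[(3-methylbut-2-en-1-yl)oxy]benzoate
Conditions: prenol (1.05 eq), PPh3 (1.1 eq), DIAD (1.1 eq), THF, 0 °C → rt, 4 h
Reagents that add atoms: 3-methylbut-2-en-1-ol (prenol), CC(C)=CCO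
Why: Mitsunobu etherification; the 4-OH is the only hydroxyl not hydrogen-bonded to the ester and the most acidic, so it alone is alkylated.

Step 2
Reactants: 2 methyl 2,6-dihydroxy-4-[(3-methylbut-2-en-1-yl)oxy]benzoate
Product: 3 methyl 2,4,6-trihydroxy-3-(2-methylbut-3-en-2-yl)benzoate
Conditions: PhNEt2, 180 °C, sealed tube, Ar, 1.5 h
Reagents that add atoms: none
Why: Aromatic Claisen rearrangement ([3,3] shift with allyl inversion, then rearomatising tautomerisation); the two ortho positions of the ether are equivalent, so one product forms, and the amine solvent suppresses acid-catalysed cyclisation of the product.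

Step 3
Reactants: 3 methyl 2,4,6-trihydroxy-3-(2-methylbut-3-en-2-yl)benzoate
Product: 4 methyl 2,4,6-trihydroxy-3-iodo-5-(2-methylbut-3-en-2-yl)benzoate
Conditions: I2 (1.0 eq), NaHCO3 (1.5 eq), THF/H2O 1:1, 0 °C, 30 min, dark
Reagents that add atoms: iodine, II
Why: Electrophilic aromatic iodination at the only remaining ring C–H of a phloroglucinol; with exactly one equivalent at 0 °C the phenoxide carbon should take up iodine faster than the vinyl group can undergo iodoetherification.

Step 4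
Reactants: 5 3,5-dihydroxybenzaldehyde
Product: 6 2,6-dibromo-3,5-dihydroxybenzaldehyde
Conditions: NBS (2.05 eq), MeCN, −20 → 0 °C, 1 h
Reagents that add atoms: N-bromosuccinimide, O=C1CCC(=O)N1Br
Why: Electrophilic aromatic bromination; each bromine enters para to one hydroxyl and ortho to the other, and the carbon between the two hydroxyls reacts last, as in resorcinol → 4,6-dibromoresorcinol.

Step 5
Reactants: 6 2,6-dibromo-3,5-dihydroxybenzaldehyde
Product: 7 3,5-dihydroxy-2,6-bis(3-methylbut-2-en-1-yl)benzaldehyde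
Conditions: tributyl(prenyl)stannane (2.6 eq), Pd(PPh3)4 (10 mol%), DMF, 95 °C, 16 h, Ar
Reagents that add atoms: tributyl(3-methylbut-2-en-1-yl)stannane, CCCC[Sn](CCCC)(CCCC)CC=C(C)C
Why: Twofold Migita–Kosugi–Stille coupling; both C–Br bonds are ortho to the formyl group and activated for oxidative addition, the prenyl group is transferred through its CH2 end, and the neutral conditions tolerate the aldehyde and free phenols.

Step 6
Reactants: 7 3,5-dihydroxy-2,6-bis(3-methylbut-2-en-1-yl)benzaldehyde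
Product: 8 5-ethynyl-4,6-bis(3-methylbut-2-en-1-yl)benzene-1,3-diol
Conditions: dimethyl (1-diazo-2-oxopropyl)phosphonate (2 eq), K2CO3 (5 eq), MeOH, 0 °C → rt, 18 h
Reagents that add atoms: dimethyl (1-diazo-2-oxopropyl)phosphonate, CC(=O)C(=[N+]=[N-])P(=O)(OC)OC
Why: Seyferth–Gilbert homologation with the Bestmann–Ohira reagent turns the aldehyde into the terminal alkyne under carbonate/methanol conditions that leave prenyl groups and phenols untouched.

Step 7
Reactants: 4 methyl 2,4,6-trihydroxy-3-iodo-5-(2-methylbut-3-en-2-yl)benzoate; 8 5-ethynyl-4,6-bis(3-methylbut-2-en-1-yl)benzene-1,3-diol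
Product: 10 methyl 2-[3,5-dihydroxy-2,6-bis(3-methylbut-2-en-1-yl)phenyl]-4,6-dihydroxy-7-(2-methylbut-3-en-2-yl)-1-benzofuran-5-carboxylate, via diarylalkyne 9 (not isolated)
Conditions: PdCl2(PPh3)2 (3 mol%), CuI (6 mol%), MgCl2 (1.2 eq), Et3N (6 eq), DMF, rt 3 h then 65 °C 8 h, Ar
Reagents that add atoms: none
Why: Proposed new method: a magnesium-chelate-gated, site-selective Sonogashira coupling–5-endo-dig oxycyclisation on unprotected partners; Pd/Cu first joins 4 and 8 to alkyne 9, whose triple bond lies between two different hydroxyls; MgCl2/Et3N places Mg2+ in the less hindered salicylate pocket (2-O−/ester C=O, six-membered chelate) and so takes the 2-oxygen out of play; the free 4-phenoxide, the most acidic one (para to the ester) and pressed toward the alkyne by the neighbouring quaternary carbon, then adds anti to the Cu/Pd-activated alkyne carbon that carries the aryl group, and protodemetalation gives the furan C2–O1 bond with the 1,1-dimethylallyl group at C7; closest known reaction type: Pd/Cu domino coupling–cyclisation of o-iodophenols with 1-alkynes (Castro–Stephens/Cacchi benzofuran synthesis), where a Lewis-acid gate choosing between two ortho-hydroxyls has not been shown.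

Step 8
Reactants: 10 methyl 2-[3,5-dihydroxy-2,6-bis(3-methylbut-2-en-1-yl)phenyl]-4,6-dihydroxy-7-(2-methylbut-3-en-2-yl)-1-benzofuran-5-carboxylate
Product: 12 2-[3,5-dihydroxy-2,6-bis(3-methylbut-2-en-1-yl)phenyl]-7-(2-methylbut-3-en-2-yl)-1-benzofuran-4,6-diol, via carboxylic acid 11 (not isolated)
Conditions: KOH (20 eq), H2O/DMSO 1:1, 100 °C, 6 h, Ar; then AcOH to pH 5, 70 °C, 1 h
Reagents that add atoms: none
Why: Ester hydrolysis followed by protodecarboxylation of a 2,6-dihydroxy-4-oxybenzoic acid, which loses CO2 on ipso-protonation as readily as 2,4,6-trihydroxybenzoic acid does; base and weak acid leave the three allyl-type groups intact.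

**Compound list**
1 | methyl 2,4,6-trihydroxybenzoate | COC(=O)c1c(O)cc(O)cc1O | starting material
2 | methyl 2,6-dihydroxy-4-[(3-methylbut-2-en-1-yl)oxy]benzoate | COC(=O)c1c(O)cc(OCC=C(C)C)cc1O | intermediate
3 | methyl 2,4,6-trihydroxy-3-(2-methylbut-3-en-2-yl)benzoate | COC(=O)c1c(O)cc(O)c(C(C)(C)C=C)c1O | intermediate
4 | methyl 2,4,6-trihydroxy-3-iodo-5-(2-methylbut-3-en-2-yl)benzoate | COC(=O)c1c(O)c(I)c(O)c(C(C)(C)C=C)c1O | intermediate
5 | 3,5-dihydroxybenzaldehyde | O=Cc1cc(O)cc(O)c1 | starting material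
6 | 2,6-dibromo-3,5-dihydroxybenzaldehyde | O=Cc1c(Br)c(O)cc(O)c1Br | intermediate
7 | 3,5-dihydroxy-2,6-bis(3-methylbut-2-en-1-yl)benzaldehyde | O=Cc1c(CC=C(C)C)c(O)cc(O)c1CC=C(C)C | intermediate
8 | 5-ethynyl-4,6-bis(3-methylbut-2-en-1-yl)benzene-1,3-diol | C#Cc1c(CC=C(C)C)c(O)cc(O)c1CC=C(C)C | intermediate
9 | methyl 3-{[3,5-dihydroxy-2,6-bis(3-methylbut-2-en-1-yl)phenyl]ethynyl}-2,4,6-trihydroxy-5-(2-methylbut-3-en-2-yl)benzoate | COC(=O)c1c(O)c(C#Cc2c(CC=C(C)C)c(O)cc(O)c2CC=C(C)C)c(O)c(C(C)(C)C=C)c1O | intermediate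
10 | methyl 2-[3,5-dihydroxy-2,6-bis(3-methylbut-2-en-1-yl)phenyl]-4,6-dihydroxy-7-(2-methylbut-3-en-2-yl)-1-benzofuran-5-carboxylate | C=CC(C)(C)c1c(O)c(C(=O)OC)c(O)c2cc(-c3c(CC=C(C)C)c(O)cc(O)c3CC=C(C)C)oc12 | intermediate
11 | 2-[3,5-dihydroxy-2,6-bis(3-methylbut-2-en-1-yl)phenyl]-4,6-dihydroxy-7-(2-methylbut-3-en-2-yl)-1-benzofuran-5-carboxylic acid | C=CC(C)(C)c1c(O)c(C(=O)O)c(O)c2cc(-c3c(CC=C(C)C)c(O)cc(O)c3CC=C(C)C)oc12 | intermediate
12 | 2-[3,5-dihydroxy-2,6-bis(3-methylbut-2-en-1-yl)phenyl]-7-(2-methylbut-3-en-2-yl)-1-benzofuran-4,6-diol (CNP0115465.0) | C=CC(C)(C)c1c(O)cc(O)c2cc(-c3c(CC=C(C)C)c(O)cc(O)c3CC=C(C)C)oc12 | target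

**Step count and risks**
Total steps: 8. Longest linear sequence: 5 (1 → 2 → 3 → 4 → 10 → 12, or 5 → 6 → 7 → 8 → 10 → 12).

The three steps most likely to fail:

Step 7 (the proposed new step). The risk is that the magnesium gate and the acidity bias do not fully suppress closure through the ester-chelated 2-OH, or that coupling of the unprotected partners stalls. The fallback uses known chemistry only and sets out from 3. Hydrolysis and decarboxylation (KOH, H2O/MeOH, then AcOH) lead through 2,4,6-trihydroxy-3-(2-methylbut-3-en-2-yl)benzoic acid F1 to 2-(2-methylbut-3-en-2-yl)benzene-1,3,5-triol F2. The one hydroxyl not flanked by the quaternary carbon is silylated (TIPSCl 1.0 eq, imidazole, DMF, 0 °C) to 2-(2-methylbut-3-en-2-yl)-5-{[tri(propan-2-yl)silyl]oxy}benzene-1,3-diol F3. Iodination (I2, NaHCO3) at one of the two equivalent ring positions gives 4-iodo-2-(2-methylbut-3-en-2-yl)-5-{[tri(propan-2-yl)silyl]oxy}benzene-1,3-diol F4. Standard Pd/Cu Sonogashira coupling with 8 (Et3N, DMF, 65 °C) passes through 4-{[3,5-dihydroxy-2,6-bis(3-methylbut-2-en-1-yl)phenyl]ethynyl}-2-(2-methylbut-3-en-2-yl)-5-{[tri(propan-2-yl)silyl]oxy}benzene-1,3-diol F5. In F5 the only free hydroxyl ortho to the alkyne is the one beside the 1,1-dimethylallyl group, so it closes in the same flask to 5-[6-hydroxy-7-(2-methylbut-3-en-2-yl)-4-{[tri(propan-2-yl)silyl]oxy}-1-benzofuran-2-yl]-4,6-bis(3-methylbut-2-en-1-yl)benzene-1,3-diol F6. TBAF in THF removes the silyl group and the sequence comes back to the route at 12.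

Step 2 (thermal Claisen). The risk is that the new ortho-(1,1-dimethylallyl)phenol cyclises onto its own alkene or rearranges further at 180 °C. The fallback sets out from 2 and replaces the free-phenol rearrangement by a protect–rearrange–trap–deprotect sequence. Acetylation (Ac2O, pyridine, DMAP) gives methyl 2,6-bis(acetyloxy)-4-[(3-methylbut-2-en-1-yl)oxy]benzoate F7. Heating F7 in PhNEt2 with Ac2O/NaOAc at 190 °C forms the rearranged phenol methyl 2,6-bis(acetyloxy)-4-hydroxy-3-(2-methylbut-3-en-2-yl)benzoate F8, which is acetylated as it forms to methyl 2,4,6-tris(acetyloxy)-3-(2-methylbut-3-en-2-yl)benzoate F9. Methanolysis (K2CO3, MeOH, rt) comes back to the route at 3.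

Step 5 (twofold Stille coupling). The risks are a hindered second coupling, branched (γ) prenyl transfer, or allylation of the aldehyde. The fallback sets out from 5, bypasses 6, and installs the prenyl groups through C–O bonds and sigmatropic shifts instead of cross-coupling. Pd-catalysed allylic etherification (Pd(PPh3)4, methyl 2-methylbut-3-en-2-yl carbonate, THF) gives 3,5-bis[(2-methylbut-3-en-2-yl)oxy]benzaldehyde F10. Heating in PhNEt2 at 130 °C brings about two aromatic Claisen rearrangements, through 3-hydroxy-2-(3-methylbut-2-en-1-yl)-5-[(2-methylbut-3-en-2-yl)oxy]benzaldehyde F11. Each ether should migrate to the carbon beside the formyl group, which is ortho to the acceptor and para to the other oxygen, rather than to the carbon between the two oxygens. The sequence comes back to the route at 7.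

**Further compounds**
F1 | step 7 | 2,4,6-trihydroxy-3-(2-methylbut-3-en-2-yl)benzoic acid | C=CC(C)(C)c1c(O)cc(O)c(C(=O)O)c1O
F2 | step 7 | 2-(2-methylbut-3-en-2-yl)benzene-1,3,5-triol | C=CC(C)(C)c1c(O)cc(O)cc1O
F3 | step 7 | 2-(2-methylbut-3-en-2-yl)-5-{[tri(propan-2-yl)silyl]oxy}benzene-1,3-diol | C=CC(C)(C)c1c(O)cc(O[Si](C(C)C)(C(C)C)C(C)C)cc1O
F4 | step 7 | 4-iodo-2-(2-methylbut-3-en-2-yl)-5-{[tri(propan-2-yl)silyl]oxy}benzene-1,3-diol | C=CC(C)(C)c1c(O)cc(O[Si](C(C)C)(C(C)C)C(C)C)c(I)c1O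
F5 | step 7 | 4-{[3,5-dihydroxy-2,6-bis(3-methylbut-2-en-1-yl)phenyl]ethynyl}-2-(2-methylbut-3-en-2-yl)-5-{[tri(propan-2-yl)silyl]oxy}benzene-1,3-diol | C=CC(C)(C)c1c(O)cc(O[Si](C(C)C)(C(C)C)C(C)C)c(C#Cc2c(CC=C(C)C)c(O)cc(O)c2CC=C(C)C)c1O
F6 | step 7 | 5-[6-hydroxy-7-(2-methylbut-3-en-2-yl)-4-{[tri(propan-2-yl)silyl]oxy}-1-benzofuran-2-yl]-4,6-bis(3-methylbut-2-en-1-yl)benzene-1,3-diol | C=CC(C)(C)c1c(O)cc(O[Si](C(C)C)(C(C)C)C(C)C)c2cc(-c3c(CC=C(C)C)c(O)cc(O)c3CC=C(C)C)oc12
F7 | step 2 | methyl 2,6-bis(acetyloxy)-4-[(3-methylbut-2-en-1-yl)oxy]benzoate | COC(=O)c1c(OC(C)=O)cc(OCC=C(C)C)cc1OC(C)=O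
F8 | step 2 | methyl 2,6-bis(acetyloxy)-4-hydroxy-3-(2-methylbut-3-en-2-yl)benzoate | COC(=O)c1c(OC(C)=O)cc(O)c(C(C)(C)C=C)c1OC(C)=O
F9 | step 2 | methyl 2,4,6-tris(acetyloxy)-3-(2-methylbut-3-en-2-yl)benzoate | COC(=O)c1c(OC(C)=O)cc(OC(C)=O)c(C(C)(C)C=C)c1OC(C)=O
F10 | step 5 | 3,5-bis[(2-methylbut-3-en-2-yl)oxy]benzaldehyde | O=Cc1cc(OC(C)(C)C=C)cc(OC(C)(C)C=C)c1
F11 | step 5 | 3-hydroxy-2-(3-methylbut-2-en-1-yl)-5-[(2-methylbut-3-en-2-yl)oxy]benzaldehyde | O=Cc1cc(OC(C)(C)C=C)cc(O)c1CC=C(C)C
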